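Remark on the chemistry: the chain is numbered C7 (benzylic carbinol), C8 (aryloxy carbon) and C9 (CH2OH); ring A is the 4-hydroxy-3,5-dimethoxyphenyl ring (C1 on C7) and ring B the 4-allyl-2,6-dimethoxyphenyl ring (primed locants, ether oxygen on C4′). A CIP check of the target gives 7R,8S, the erythro (anti O7/O8) isomer; every structure below was checked against this assignment and none needed correcting.

## Structural features

Compound 13 is an 8-O-4′ neolignan with no ring other than its two benzene rings: a C7–C8–C9 chain whose benzylic carbinol C7 is bonded to C1 of ring A, whose C8 carries an ether oxygen to C4′ of ring B, and whose C9 is a primary alcohol. The only stereocentres, C7 (R) and C8 (S), are adjacent and erythro, that is, O7 and O8 are anti when C1–C7–C8–C9 is drawn as a zigzag; no ring can relay configuration, so the pair must be set by acyclic control. The fragile groups are the terminal allyl group on ring B (it excludes hydrogenolysis, hydroboration, ozonolysis and conditions that move the double bond), the C7 carbinol, which ionises easily because it is para to an oxygen on an electron-rich ring (by acid, or by base through a quinone methide once the phenol is free), and the two easily oxidised arenes. The C8–O–C4′ ether is flanked on ring B by two methoxy groups, so the phenol oxygen is a hindered nucleophile and C4′ a poor electrophile. The real difficulty is therefore to make this hindered secondary alkyl aryl ether with defined configuration at C8 and then to set C7 anti to it without epimerising C8, whose hydrogen is acidic in every carbonyl precursor. The key step turns the C8–O(ring B) bond into the controlling element: in aldehyde 9 it is the polar substituent that orients the C7 carbonyl group, so that the ring A titanium reagent 11 forms the C1–C7 bond on the face that gives 7R.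

## Logic of the disconnections

13 ⇒ 12. Only two O–Si bonds are cut, at the ring A phenol oxygen and at O9. Both hydroxyls must be masked while an organometallic reagent is present, and the same silyl type on both lets one fluoride treatment finish the synthesis. No skeletal simplification results, but the last step becomes a pure unmasking. The demand is that the unmasking neither ionises C7 nor touches the allyl group, so buffered fluoride is planned and acid, hydrogenolysis and oxidative deprotection are excluded.

12 ⇒ 9 + 11 (11 ⇐ 10 ⇐ 7). The C1–C7 bond between ring A and the benzylic carbinol is cut. This is the most convergent cut: it separates a ring A arene, one step from a commercial phenol, from a three-carbon unit that already carries ring B and C8, and it creates C7 next to C8 so that C8 can control it. The forward step must follow the non-chelated Felkin–Anh course at the formyl group of 9, and the reagent must be too weakly basic to enolise 9 at C8. Three choices answer this: the titanium triisopropoxide reagent 11 instead of 10 itself, a slight excess of the titanium chloride over n-BuLi so that no 10 survives, and non-chelating silyl groups on O9 and on the ring A oxygen.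

9 ⇒ 5. No skeletal bond is cut; C7 is taken back from the aldehyde to the ester oxidation level, because 5 is configurationally robust and storable and 9 is not. The demand is a reduction that stops at the aldehyde stage (through 8) and a base-free work-up. For that reason 9 is made last, kept cold and used without chromatography, with the arene partner 7 already in hand.

5 ⇒ 3 + 4. The C8–O bond to ring B is cut on the alkyl side. The hindered phenol oxygen of 4 then acts as the nucleophile at an sp3 carbon activated by the neighbouring ester, instead of a bond having to be made to the doubly ortho-substituted C4′. The cut removes ring B with its allyl group in one operation and traces C8 back to a hydroxy ester. The demand is an SN2 displacement with complete inversion at a secondary carbon, so the carbinol must have the configuration opposite to the ether (2R in 3, 2S in 5), and elimination or loss of the O9 silyl group must not compete.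

3 ⇒ 2 ⇒ 1. The O9–Si bond and then the two C–O bonds of the isopropylidene acetal are cut, arriving at a commercial chiral-pool ester that supplies C7, C8 and C9 with C8 as a single enantiomer. The acetal cannot be kept because O8 must be free while O9 is protected. The demands are acetal removal without ester hydrolysis (methanolysis, where ester exchange is degenerate) and selective silylation of the primary hydroxyl of 2.

7 ⇒ 6. The phenolic O–Si bond is cut, giving a commercial bromophenol. The demand is a group that survives n-BuLi at low temperature and leaves with fluoride together with the O9 group.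

## Other disconnections considered

Alternative 1: The cut is the O8–C4′ bond on the aryl side. In the forward sense the C8 hydroxyl of the O7,O9-silylene-protected erythro triol A1 would be deprotonated with KN(SiMe3)2. The alkoxide would attack C4 of 4-fluoro-3,5-dimethoxybenzaldehyde A2, para to the formyl group, through a Meisenheimer adduct that loses fluoride to give the aryl ether A3.
- In its favour: the C8–O bond is never broken, so C8 keeps its configuration by retention and no epimerisable aldehyde appears anywhere. The trans-diequatorial six-membered silylene ring holds the erythro relationship and presents an equatorial alkoxide.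
- Against it here: the fluorine of A2 lies between two methoxy groups, which shield C4 and donate into the ring, with only one para acceptor to stabilise the adduct. The nucleophile is a hindered secondary alkoxide that could also add to the formyl group. A1 needs both stereocentres set beforehand, and asymmetric dihydroxylation of an E-alkene would give the threo, not the erythro, triol, so an inversion or another construction would be needed. A3 carries a formyl group where the target has an allyl group, two carbons short, which would cost about three further steps (reduction, activation, vinyl cross-coupling) before desilylation.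
- Comparison: on structure, A3 is a less advanced key-step product than 12. On mechanism, this plan is the better one for configurational security in the ether-forming event (retention instead of a Mitsunobu inversion) and the equal of the chosen plan in its fluoride end-game, but the weaker one in the intrinsic reactivity of the bond-forming step. On step economy it would be several steps longer.

Alternative 2: The cut is the C8–C9 bond. The α-aryloxy ketone A4, which would come from O-alkylation of 4 at a primary carbon, would be converted into its (Z)-trimethylsilyl enol ether A5. A5 would add to aqueous formaldehyde A6 under Sc(OTf)3 and a chiral 2,2′-bipyridine diol ligand (a Mukaiyama-type aldol reaction in a water-containing medium), the catalyst selecting the enantioface at C8 to give the β-hydroxy ketone A7. A diastereoselective reduction at C7 and desilylation would follow.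
- In its favour: chirality comes from a catalyst and not from a stoichiometric chiral-pool reagent, the C1 unit is the cheapest possible, no phosphine or azo waste arises and no cryogenic organometallic is needed. The hindered phenol 4 is alkylated at a primary carbon, which is easier than a Mitsunobu reaction at a secondary carbon. On these points it is the better plan.
- Against it here: this catalyst system is established for enol ethers with alkyl groups on the nucleophilic carbon, whereas A5 carries a bulky, potentially coordinating aryloxy group there, so the level of enantioface selection is not assured. Z-selective enol silane formation is required. In A7 the C8–H lies between an aryl ketone and an aryloxy group, so racemisation, dehydration and retro-aldol cleavage are possible. C7 must then be set by a reduction that needs chelation control to give the erythro isomer (Felkin–Anh hydride delivery leads to threo), with the weakly basic ether oxygen as the chelating site.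
- Comparison: the step count would be about equal (roughly seven). Structurally both plans let C8 control C7, but here two stereochemical events are uncertain (enantioselectivity and diastereoselectivity) against one in the chosen plan, where C8 comes from 1 by inversion. Mechanistically the chosen Felkin addition works with the poor donor character of the aryloxy oxygen, whereas the reduction after A7 would have to work against it.

Alternative 3: The cut is the C7–H bond, made together with a resolution at C8. In the racemic keto ester A8 the C8–H lies between a ketone and an ester and should exchange through the enol in neutral buffer. An NADPH-dependent ketoreductase with cofactor recycling would reduce it; if one enantiomer reacts much faster and hydride is delivered to one face, both centres are fixed at once as the erythro hydroxy ester A9. Reduction of the ester to the C9 alcohol and desilylation would complete the synthesis.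
- In its favour: one catalytic step sets both stereocentres from a racemate with, in principle, complete conversion, at ambient temperature in water, without organolithium reagents, phosphines or azo compounds. On safety, waste and stereo-convergence it is the better plan. A8 should be reachable in a few steps from 4 by O-alkylation and C-acylation.
- Against it here: the ketone is flanked by two bulky groups bearing ortho-substituted arenes, and an enzyme that accepts it with the required anti sense would have to be found by screening, since many ketoreductases give syn products with α-substituted β-keto esters. The substrate is poorly soluble in water. The β-keto ester and the aryl silyl ether could hydrolyse during long incubations. The later hydride reduction of the ester must spare the allyl group and avoid retro-aldol loss of the C7–C8 bond.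
- Comparison: the step count should be equal or one lower. Structurally A9 has C9 at the wrong oxidation level, so a redox step follows the key step, whereas in the chosen plan C9 is an alcohol throughout. Mechanistically the chosen plan rests on a predictable substrate model and this one on an empirical enzyme fit. The two are equal in needing a final fluoride deprotection.

Key step: step 6

## Steps

Step 1
Reactants: 1 methyl (R)-2,2-dimethyl-1,3-dioxolane-4-carboxylate
Product: 2 methyl (R)-2,3-dihydroxypropanoate
Conditions: Amberlyst 15 (H+ form), MeOH, rt; filter, concentrate
Reagents that add atoms: none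
Why: Acid-catalysed transketalisation in methanol removes the isopropylidene group as its dimethyl acetal; methanol makes any ester exchange degenerate, the C8 centre is not involved, and filtering off the resin avoids an aqueous work-up of the water-soluble diol.

Step 2
Reactants: 2 methyl (R)-2,3-dihydroxypropanoate
Product: 3 methyl (R)-3-(tert-butyldimethylsilyloxy)-2-hydroxypropanoate
Conditions: TBSCl (1.05 equiv), imidazole, CH2Cl2, 0 °C
Reagents that add atoms: tert-butyldimethylsilyl chloride, CC(C)(C)[Si](C)(C)Cl
Why: Imidazole-mediated silylation is selective for the unhindered primary hydroxyl; the secondary hydroxyl next to the ester is more hindered and less nucleophilic and stays free for step 3.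

Step 3
Reactants: 3 methyl (R)-3-(tert-butyldimethylsilyloxy)-2-hydroxypropanoate; 4 4-allyl-2,6-dimethoxyphenol
Product: 5 methyl (S)-2-(4-allyl-2,6-dimethoxyphenoxy)-3-(tert-butyldimethylsilyloxy)propanoate
Conditions: PPh3, DIAD, THF, 0 °C to rt
Reagents that add atoms: none
Why: Mitsunobu etherification: the alkoxyphosphonium ion formed on the C8 oxygen of 3 is displaced by the phenoxide of 4 in an SN2 reaction with inversion, turning the 2R carbinol into the 2S aryl ether that is C8 of the target; displacement next to an ester is fast and an SN1 pathway is disfavoured there, which offsets the hindrance of the 2,6-dimethoxyphenol.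

Step 4
Reactants: 6 4-bromo-2,6-dimethoxyphenol
Product: 7 (4-bromo-2,6-dimethoxyphenoxy)(tert-butyl)dimethylsilane
Conditions: TBSCl, imidazole, DMF, rt
Reagents that add atoms: tert-butyldimethylsilyl chloride, CC(C)(C)[Si](C)(C)Cl
Why: Routine silylation of a phenol; the silyl ether masks the acidic hydroxyl during the halogen–metal exchange of step 6 and matches the O9 group so that one fluoride treatment removes both.

Step 5
Reactants: 5 methyl (S)-2-(4-allyl-2,6-dimethoxyphenoxy)-3-(tert-butyldimethylsilyloxy)propanoate
Product: 9 (S)-2-(4-allyl-2,6-dimethoxyphenoxy)-3-(tert-butyldimethylsilyloxy)propanal, via diisobutylaluminium hemiacetal 8 (not isolated)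
Conditions: iBu2AlH (1.1 equiv), CH2Cl2, −78 °C; MeOH, −78 °C; aq. potassium sodium tartrate
Reagents that add atoms: none
Why: Partial reduction of an ester by iBu2AlH: at −78 °C in a non-coordinating solvent the tetrahedral species 8 is held intact by aluminium coordination to the α-aryloxy oxygen and releases the aldehyde only on the cold protic quench; no base is present, so C8 keeps its configuration, and 9 is dried and used at once without chromatography.

Step 6
Reactants: 7 (4-bromo-2,6-dimethoxyphenoxy)(tert-butyl)dimethylsilane; 9 (S)-2-(4-allyl-2,6-dimethoxyphenoxy)-3-(tert-butyldimethylsilyloxy)propanal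
Product: 12 (1R,2S)-2-(4-allyl-2,6-dimethoxyphenoxy)-3-(tert-butyldimethylsilyloxy)-1-[4-(tert-butyldimethylsilyloxy)-3,5-dimethoxyphenyl]propan-1-ol, via aryllithium 10 (not isolated), via aryltitanium triisopropoxide 11 (not isolated)
Conditions: 7 (1.5 equiv), n-BuLi (1.45 equiv), THF, −78 °C; ClTi(OiPr)3 (1.6 equiv), −78 to −40 °C; then 9, −78 to −20 °C; aq. NH4Cl
Reagents that add atoms: none
Why: Bromine–lithium exchange on 7 gives 10, which ClTi(OiPr)3 transmetalates to the tetravalent aryltitanium 11; this adds through a cyclic four-centre transition state to the C7 carbonyl of 9, forming the C1–C7 bond, and aqueous work-up frees the C7 carbinol of 12. The closest known reaction type is the non-chelation-controlled (Felkin–Anh) 1,2-addition of organotitanium triisopropoxides and ArMgBr reagents to α-alkoxy and α-silyloxy aldehydes. No ring is closed. The new C7 centre is controlled by the existing C8 centre: in the polar Felkin–Anh transition state the C8–OAr bond is antiperiplanar to the forming C–C bond, the CH2OSi group lies beside the carbonyl oxygen and the aryl group travels past the C8 hydrogen, which on the (S)-aldehyde is the face that gives 7R, the anti (erythro) O7/O8 pair; the Cornforth dipole-minimised arrangement predicts the same face. The selectivity needed is Felkin over chelate attack, and three features secure it: the C8 oxygen is an aryl ether hemmed in by two methoxy groups and is a poor donor, the O9 silyl ether is likewise non-chelating, and the Ti(OiPr)3 centre is a weak Lewis acid with bulky alkoxide ligands. The titanium reagent is far less basic than 10, which protects the acidic C8–H of 9 against enolisation and the β-silyloxy group against elimination, so the enantiomeric purity set in step 3 should be carried into 12. A silyl shift from O9 to the new O7 alkoxide would be harmless because step 7 removes both silyl groups.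

Step 7
Reactants: 12 (1R,2S)-2-(4-allyl-2,6-dimethoxyphenoxy)-3-(tert-butyldimethylsilyloxy)-1-[4-(tert-butyldimethylsilyloxy)-3,5-dimethoxyphenyl]propan-1-ol
Product: 13 (1R,2S)-2-(4-allyl-2,6-dimethoxyphenoxy)-1-(4-hydroxy-3,5-dimethoxyphenyl)propane-1,3-diol
Conditions: Bu4NF (3 equiv), AcOH (3 equiv), THF, 0 °C to rt
Reagents that add atoms: none
Why: Fluoride-induced cleavage of both Si–O bonds (the aryl silyl ether first, the primary one more slowly), driven by the strong Si–F bond; acetic acid buffers the phenoxide and alkoxide that form, so the para-hydroxybenzylic C7 centre meets neither strong base (no quinone-methide pathway) nor acid, and the allyl group and both stereocentres are untouched.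

## Compound list

1 | methyl (R)-2,2-dimethyl-1,3-dioxolane-4-carboxylate | COC(=O)[C@H]1COC(C)(C)O1 | starting material
2 | methyl (R)-2,3-dihydroxypropanoate | COC(=O)[C@H](O)CO | intermediate
3 | methyl (R)-3-(tert-butyldimethylsilyloxy)-2-hydroxypropanoate | COC(=O)[C@H](O)CO[Si](C)(C)C(C)(C)C | intermediate
4 | 4-allyl-2,6-dimethoxyphenol | C=CCc1cc(OC)c(O)c(OC)c1 | starting material
5 | methyl (S)-2-(4-allyl-2,6-dimethoxyphenoxy)-3-(tert-butyldimethylsilyloxy)propanoate | C=CCc1cc(OC)c(O[C@@H](CO[Si](C)(C)C(C)(C)C)C(=O)OC)c(OC)c1 | intermediate
6 | 4-bromo-2,6-dimethoxyphenol | Oc1c(OC)cc(Br)cc1OC | starting material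
7 | (4-bromo-2,6-dimethoxyphenoxy)(tert-butyl)dimethylsilane | CC(C)(C)[Si](C)(C)Oc1c(OC)cc(Br)cc1OC | intermediate
8 | [(2S)-2-(4-allyl-2,6-dimethoxyphenoxy)-3-(tert-butyldimethylsilyloxy)-1-methoxypropoxy]bis(2-methylpropyl)alumane (diisobutylaluminium hemiacetal of 9, both C1 epimers, formed in the flask) | C=CCc1cc(OC)c(O[C@@H](CO[Si](C)(C)C(C)(C)C)C(OC)O[Al](CC(C)C)CC(C)C)c(OC)c1 | intermediate
9 | (S)-2-(4-allyl-2,6-dimethoxyphenoxy)-3-(tert-butyldimethylsilyloxy)propanal | C=CCc1cc(OC)c(O[C@@H](CO[Si](C)(C)C(C)(C)C)C=O)c(OC)c1 | intermediate
10 | [4-(tert-butyldimethylsilyloxy)-3,5-dimethoxyphenyl]lithium (formed in the flask) | [Li]c1cc(OC)c(O[Si](C)(C)C(C)(C)C)c(OC)c1 | intermediate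
11 | [4-(tert-butyldimethylsilyloxy)-3,5-dimethoxyphenyl]tri(propan-2-yloxy)titanium (formed in the flask) | CC(C)O[Ti](OC(C)C)(OC(C)C)c1cc(OC)c(O[Si](C)(C)C(C)(C)C)c(OC)c1 | intermediate
12 | (1R,2S)-2-(4-allyl-2,6-dimethoxyphenoxy)-3-(tert-butyldimethylsilyloxy)-1-[4-(tert-butyldimethylsilyloxy)-3,5-dimethoxyphenyl]propan-1-ol | C=CCc1cc(OC)c(O[C@@H](CO[Si](C)(C)C(C)(C)C)[C@H](O)c2cc(OC)c(O[Si](C)(C)C(C)(C)C)c(OC)c2)c(OC)c1 | intermediate
13 | (1R,2S)-2-(4-allyl-2,6-dimethoxyphenoxy)-1-(4-hydroxy-3,5-dimethoxyphenyl)propane-1,3-diol | C=CCc1cc(OC)c(O[C@@H](CO)[C@H](O)c2cc(OC)c(O)c(OC)c2)c(OC)c1 | target

## Step count and least certain steps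

Total: 7 steps. Longest linear sequence: 6 steps (steps 1, 2, 3, 5, 6, 7); the ring A branch (step 4) joins at step 6.

**Step 6 (key step).** The most likely failure is erosion of facial selectivity. If part of the addition runs through a chelated arrangement (titanium or residual lithium bridging the carbonyl oxygen and O8 or an ortho-methoxy oxygen of ring B), the threo C7 epimer forms. A second risk is deprotonation of 9 at C8 by untransmetalated 10, which lowers the enantiomeric purity. A third is slow addition of the mild titanium reagent, leaving 9 time to lose silanol. The fallback changes how C7 is set: acylation followed by chelation-controlled hydride reduction, instead of aryl addition to an aldehyde. It sets out from 5. Aminolysis with Me(MeO)NH·HCl and i-PrMgCl in THF at −20 °C would give the Weinreb amide (S)-2-(4-allyl-2,6-dimethoxyphenoxy)-3-(tert-butyldimethylsilyloxy)-N-methoxy-N-methylpropanamide F1. Addition of 10 (from 7 and n-BuLi, THF, −78 °C) and collapse of the chelated adduct on work-up would give the ketone (S)-2-(4-allyl-2,6-dimethoxyphenoxy)-3-(tert-butyldimethylsilyloxy)-1-[4-(tert-butyldimethylsilyloxy)-3,5-dimethoxyphenyl]propan-1-one F2. Reduction of F2 with Zn(BH4)2 in Et2O at −30 °C should pass through the five-membered zinc chelate of the carbonyl oxygen and O8, with hydride entering past the C8 hydrogen; this corresponds to the 7R (erythro) alcohol, and the fallback comes back to the route at 12.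

**Step 3.** The most likely failure is slow SN2 displacement at the congested alkoxyphosphonium centre, because the phenoxide oxygen of 4 is flanked by two methoxy groups. The reduced azodicarboxylate would then compete as the nucleophile, or the activated alcohol would simply be returned. The fallback replaces the redox condensation by separate activation and displacement, and sets out from 3. Tf2O and 2,6-lutidine in CH2Cl2 at −78 °C would give, with retention, methyl (R)-3-(tert-butyldimethylsilyloxy)-2-(trifluoromethylsulfonyloxy)propanoate F3. Displacement with the potassium phenoxide of 4 (K2CO3, MeCN, −20 °C to rt) should proceed by SN2 with inversion, and the fallback comes back to the route at 5.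

**Step 5.** The most likely failure is collapse of 8 before the quench, so that the freed aldehyde is reduced further and a mixture with unchanged 5 results; partial epimerisation at C8 during work-up or concentration is a second risk. The fallback separates reduction and oxidation, and sets out from 5. Excess iBu2AlH (2.5 equiv, CH2Cl2, −78 to 0 °C) would give (R)-2-(4-allyl-2,6-dimethoxyphenoxy)-3-(tert-butyldimethylsilyloxy)propan-1-ol F4 without touching the allyl group. Dess–Martin oxidation buffered with NaHCO3 (CH2Cl2, 0 °C) would then form the aldehyde under non-basic conditions, and the fallback comes back to the route at 9.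

**Step 7.** The most likely failure follows from slow cleavage of the primary silyl ether, which keeps the molecule under fluoride after the ring A phenoxide is already free; expulsion of the C7 oxygen through a para-quinone methide would then scramble C7. The fallback unmasks in two stages under non-basic conditions, and sets out from 12. KHF2 in MeOH at rt should cleave only the aryl silyl ether, giving (1R,2S)-2-(4-allyl-2,6-dimethoxyphenoxy)-3-(tert-butyldimethylsilyloxy)-1-(4-hydroxy-3,5-dimethoxyphenyl)propan-1-ol F5. Et3N·3HF in THF at rt would then remove the primary silyl group, and the fallback comes back to the route at 13.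

## Further compounds

F1 | step 6 | (S)-2-(4-allyl-2,6-dimethoxyphenoxy)-3-(tert-butyldimethylsilyloxy)-N-methoxy-N-methylpropanamide | C=CCc1cc(OC)c(O[C@@H](CO[Si](C)(C)C(C)(C)C)C(=O)N(C)OC)c(OC)c1
F2 | step 6 | (S)-2-(4-allyl-2,6-dimethoxyphenoxy)-3-(tert-butyldimethylsilyloxy)-1-[4-(tert-butyldimethylsilyloxy)-3,5-dimethoxyphenyl]propan-1-one | C=CCc1cc(OC)c(O[C@@H](CO[Si](C)(C)C(C)(C)C)C(=O)c2cc(OC)c(O[Si](C)(C)C(C)(C)C)c(OC)c2)c(OC)c1
F3 | step 3 | methyl (R)-3-(tert-butyldimethylsilyloxy)-2-(trifluoromethylsulfonyloxy)propanoate | COC(=O)[C@H](OS(=O)(=O)C(F)(F)F)CO[Si](C)(C)C(C)(C)C
F4 | step 5 | (R)-2-(4-allyl-2,6-dimethoxyphenoxy)-3-(tert-butyldimethylsilyloxy)propan-1-ol | C=CCc1cc(OC)c(O[C@@H](CO[Si](C)(C)C(C)(C)C)CO)c(OC)c1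
F5 | step 7 | (1R,2S)-2-(4-allyl-2,6-dimethoxyphenoxy)-3-(tert-butyldimethylsilyloxy)-1-(4-hydroxy-3,5-dimethoxyphenyl)propan-1-ol | C=CCc1cc(OC)c(O[C@@H](CO[Si](C)(C)C(C)(C)C)[C@H](O)c2cc(OC)c(O)c(OC)c2)c(OC)c1
A1 | alternative 1 | (4R,5S)-2,2-di-tert-butyl-4-[3,5-dimethoxy-4-(triisopropylsilyloxy)phenyl]-1,3,2-dioxasilinan-5-ol | O[C@H]1CO[Si](C(C)(C)C)(C(C)(C)C)O[C@@H]1c1cc(OC)c(O[Si](C(C)C)(C(C)C)C(C)C)c(OC)c1
A2 | alternative 1 | 4-fluoro-3,5-dimethoxybenzaldehyde | O=Cc1cc(OC)c(F)c(OC)c1
A3 | alternative 1 | 4-[[(4R,5S)-2,2-di-tert-butyl-4-[3,5-dimethoxy-4-(triisopropylsilyloxy)phenyl]-1,3,2-dioxasilinan-5-yl]oxy]-3,5-dimethoxybenzaldehyde | O=Cc1cc(OC)c(O[C@H]2CO[Si](C(C)(C)C)(C(C)(C)C)O[C@@H]2c2cc(OC)c(O[Si](C(C)C)(C(C)C)C(C)C)c(OC)c2)c(OC)c1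
A4 | alternative 2 | 2-(4-allyl-2,6-dimethoxyphenoxy)-1-[3,5-dimethoxy-4-(triisopropylsilyloxy)phenyl]ethan-1-one | C=CCc1cc(OC)c(OCC(=O)c2cc(OC)c(O[Si](C(C)C)(C(C)C)C(C)C)c(OC)c2)c(OC)c1
A5 | alternative 2 | (Z)-[2-(4-allyl-2,6-dimethoxyphenoxy)-1-[3,5-dimethoxy-4-(triisopropylsilyloxy)phenyl]ethenyloxy]trimethylsilane | C=CCc1cc(OC)c(O/C=C(\O[Si](C)(C)C)c2cc(OC)c(O[Si](C(C)C)(C(C)C)C(C)C)c(OC)c2)c(OC)c1
A6 | alternative 2 | formaldehyde | C=O
A7 | alternative 2 | (S)-2-(4-allyl-2,6-dimethoxyphenoxy)-3-hydroxy-1-[3,5-dimethoxy-4-(triisopropylsilyloxy)phenyl]propan-1-one | C=CCc1cc(OC)c(O[C@@H](CO)C(=O)c2cc(OC)c(O[Si](C(C)C)(C(C)C)C(C)C)c(OC)c2)c(OC)c1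
A8 | alternative 3 | ethyl 2-(4-allyl-2,6-dimethoxyphenoxy)-3-[4-(tert-butyldimethylsilyloxy)-3,5-dimethoxyphenyl]-3-oxopropanoate (racemic) | C=CCc1cc(OC)c(OC(C(=O)OCC)C(=O)c2cc(OC)c(O[Si](C)(C)C(C)(C)C)c(OC)c2)c(OC)c1
A9 | alternative 3 | ethyl (2R,3R)-2-(4-allyl-2,6-dimethoxyphenoxy)-3-[4-(tert-butyldimethylsilyloxy)-3,5-dimethoxyphenyl]-3-hydroxypropanoate | C=CCc1cc(OC)c(O[C@@H](C(=O)OCC)[C@H](O)c2cc(OC)c(O[Si](C)(C)C(C)(C)C)c(OC)c2)c(OC)c1
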